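## The problem

The target is a 3,3'-linked biflavanone in which two 5,7-dihydroxychroman-4-ones are joined by the single bond C3–C3'; unit A carries a 4-methoxyphenyl group at C2 and unit B (primed) a 4-hydroxyphenyl group at C2'. Its four stereocentres form one chain, C2–C3–C3'–C2', with the configuration (2S,3S,2'R,3'S), so that unit A is 2,3-cis and unit B is 2',3'-trans. Both C3 and C3' are alpha to a ketone and both pyranone C2–O bonds can open by retro-oxa-Michael reaction; in unit B this lability helps, because trans is the thermodynamic arrangement, but in unit A it is the main threat, because base, fluoride or heat would erase the cis arrangement. Unit A must therefore travel with C4 at the alcohol level through every basic step, and its ketone must be released late under neutral conditions. C2 can be fixed by a catalyst and C3 set relative to it, whereas C3' and C2' must be induced across the freely rotating C3–C3' bond, which is the hardest stereochemical question. The two aryl groups differ only as methyl ether and free phenol, and five phenols have to be freed at the end without acid or base; benzyl ethers and hydrogenolysis answer both points. The enabling feature is ring A' of unit B: O1' and the acyl carbon C4' sit on the adjacent carbons C8a' and C4a', with oxygens at C5' and C7', which is the pattern left when a carboxylate adds to a 3,5-dialkoxybenzyne and the acyl group shifts to carbon, while C4'–C3'–C2' with its aryl group is then a cinnamic acid. Ring A of unit A shows the same pattern, so one aryne precursor can serve twice.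

## Retrosynthesis

**28 to 25 (end-game, no skeletal bond cut).** The target 28 comes from its pentabenzyl ether 27 by hydrogenolysis, 27 from the C4 alcohol 26 by neutral oxidation, and 26 from the silyl ether 25. The detour through the C4 alcohol keeps C3 of the cis unit from enolising until the last two steps. The C4 centre is expendable.

**25 to 23 and 5 (key cut).** Three bonds of unit B are cut: O1'–C8a', C4'–C4a' and O1'–C2'. This removes ring A' and the pyranone ring together and leaves the (E)-cinnamic acid 23 and the aryne precursor 5, which releases aryne 12 in the flask. Two neighbouring cuts were weighed: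
- Cutting C3–C3' would need an unsymmetrical coupling of two flavanone enolates, with no handle for one cis and one trans unit.
- Cutting only O1'–C2' would need the ortho-hydroxyaryl ketone made first, normally by acid-mediated acylation that the C4-oxygenated, electron-rich unit A would not survive.

The forward reaction must add the carboxylate to the correct aryne carbon, shift the acyl group to carbon, close 6-endo, and deliver the 2',3'-trans unit in the correct sense relative to C3.

**23 to 20.** The silyl ether at C4 and the free carboxyl of 23 are the two ends of the cis-fused lactone 20. The lactone holds both functions in one ring, so neither needs its own protecting group earlier. The forward step is hydrolysis, double silylation and selective cleavage of the silyl ester.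

**20 to 16 and 17.** The future C2'=C3' double bond is cut by an aldol condensation, giving the simple lactone 16 and commercial aldehyde 17. The forward step only has to give the (E)-arylidene lactone, which is the stable isomer.

**16 to 14.** The C4–H bond and the lactone C–O bond are cut. A transfer hydrogenation of racemic ketone 14 is asked to resolve C2, to set C3 cis through dynamic epimerisation, and to set C4 by the catalyst. This turns a simple racemate into a single enantiomer with three contiguous centres.

**14 to 11 and 5.** Unit A is cut exactly as unit B was (O1–C8a, C4–C4a, O1–C2), back to the benzylidenesuccinic half-ester 11 and a second portion of 5, again by way of aryne 12. The alternative, a flavone-3-acetate from a phloroglucinol ketone with later cis hydrogenation, would clash with the benzyl ethers and needs more steps.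

**11 to 9, 6 and 7.** The half-ester 11 comes from the diacid 9 through its anhydride 10, which methanol opens at the non-conjugated carbonyl. Diacid 9 comes from a Stobbe condensation of 6 and 7.

**5 to 2 and 1.** The ortho-silyl aryl triflate 5 comes from bromophenol 2 by retro-Brook rearrangement and triflation, and 2 from phenol 1 by ortho bromination.

## Roads not taken

**Alternative 1:** The cut is through C2–C3 and C2'–C3' at once. The forward key step is an asymmetric Diels–Alder reaction of the (E,E)-1,4-diaryl diene A2 with the (E)-aroylacryloyl imide A3, for example under Cu(OTf)2 with a bis(oxazoline) ligand, giving the cyclohexene A1.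
- Merits: one catalytic step sets all four stereocentres. The endo rule together with the trans dienophile gives one cis and one trans aryl/carbonyl pair, which is exactly the pattern of the target. No induction across C3–C3' is needed; in this respect the road is better than the chosen plan.
- Weak points: the two diene termini differ only by a remote para substituent, so the orientation of the cycloaddition (which aryl lands next to the aroyl group) is hardly controlled. As A1 is formulated, the aryl group on its trans side is a pivalate where the target has the methyl ether, so that terminus of A2 would have to be 4-methoxyphenyl. 1,4-Diaryl dienes are also sluggish dienes. After the cycloaddition the ring alkene must be cleaved, both alkene carbons replaced by oxygen with retention, the imide turned into the second aryl ketone and two pyranone rings closed by substitution of aryl fluorides. All of this happens while a cis centre sits next to a carbonyl group.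
- Comparison: the chosen plan sets against the better stereochemical logic of A1 a key step that delivers the finished pyranone ring directly, three steps after the key step instead of many, and a cis unit that is never a ketone under base.

**Alternative 2:** The cut is C2–C3 of unit A. The forward key step is decomposition of the alpha-diazo ketone A5 with a dirhodium tetracarboxylate such as Rh2(OAc)4 (divalent rhodium), and insertion of the carbenoid into a benzylic C–H bond of the 4-methoxybenzyl ether to give A4.
- Merits: the fragile cis unit is made last and at the ketone level, so the reduction, protection and re-oxidation of C4 are saved. The C–H bond is doubly activated (ether and electron-rich benzyl), and a chiral dirhodium catalyst could reinforce the cis selectivity. In end-game economy this road is better than the chosen plan.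
- Weak points: the carbenoid carbon carries C3'–H, and 1,2-hydride shift to the alkene is usually faster than formation of a six-membered ring by insertion. Ylide formation at the ether oxygen and addition to the anisyl ring also compete. A5 itself requires diazo transfer next to an epimerisable C3' centre in a hindered 1,4-dicarbonyl array. Two extra orthogonal protecting groups are needed.
- Comparison: the chosen plan sets a polar, precedented ring construction against these competing carbenoid pathways, and pays for it with three redox and protecting-group steps at C4.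

**Alternative 3:** The cut is O1'–C2' alone. The forward key step is dehydrogenation of the 4-hydroxybenzyl compound A7 with DDQ to the para-quinone methide A8, to which the ortho phenol of ring A' adds, giving A6.
- Merits: only the aryl group of unit B can form a quinone methide, since the anisyl group is methylated, so the two aryl groups are told apart by the target's own functionality. The conditions are not basic. A6 needs only hydrogenolysis to reach the target, which is shorter after the key step than the chosen plan.
- Weak points: A7 already contains unit A as a cis flavanone ketone with C3 inside an enolisable 1,4-dicarbonyl array, so the cis centre is exposed during the whole synthesis of A7. DDQ is also the standard reagent for dehydrogenating flavanones to flavones. The C3' centre must be made before the key step. The addition to A8 is kinetic, so the trans arrangement and its sense relative to unit A are not corrected by equilibration unless base is added, which unit A as a ketone would not tolerate. Ring A' and its ketone must be installed by separate chemistry.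
- Comparison: the chosen plan keeps unit A as an alcohol through all basic stages, builds ring A' and the pyranone in one operation and lets unit B equilibrate, but it needs two more steps at the end.

Key step: step 9

Assumption: compound 1 is taken as a purchasable dibenzyl ether of phloroglucinol.
Assumption: 14 is racemic and is drawn and named as the (2S,3R) enantiomer of its trans form; its C3 epimer may accompany it and is equally usable, because step 6 epimerises C3.

## Route

Step 1
Reactants: 1 3,5-bis(benzyloxy)phenol
Product: 2 3,5-bis(benzyloxy)-2-bromophenol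
Conditions: NBS (1.0 equiv), i-Pr2NH (10 mol %), CH2Cl2, −78 → 0 °C
Reagents that add atoms: N-bromosuccinimide, O=C1CCC(=O)N1Br
Why: Electrophilic aromatic bromination; the amine/NBS pair delivers bromine ortho to the free hydroxyl through hydrogen bonding and the position between the two benzyloxy groups is the more hindered one, so the 2-bromide should predominate and is separable from its 4-isomer.

Step 2
Reactants: 2 3,5-bis(benzyloxy)-2-bromophenol
Product: 5 3,5-bis(benzyloxy)-2-(trimethylsilyl)phenyl trifluoromethanesulfonate, via trimethylsilyl ether 3 (not isolated), via lithium silylphenoxide 4 (not isolated)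
Conditions: HN(SiMe3)2, THF, 70 °C, evaporate; n-BuLi, THF, −100 → −78 °C; Tf2O, −100 °C → rt
Reagents that add atoms: hexamethyldisilazane, C[Si](C)(C)N[Si](C)(C)C; trifluoromethanesulfonic anhydride, O=S(=O)(OS(=O)(=O)C(F)(F)F)C(F)(F)F
Why: O-Silylation, bromine–lithium exchange and retro-Brook (1,3 oxygen-to-carbon) silyl migration give the ortho-silyl phenoxide, which is triflated in the same flask; halogen–metal exchange at −100 °C is faster than benzylic deprotonation of the benzyl ethers.

Step 3
Reactants: 6 4-methoxybenzaldehyde; 7 dimethyl succinate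
Product: 9 (E)-2-(4-methoxybenzylidene)succinic acid, via potassium half-ester salt 8 (not isolated)
Conditions: KOt-Bu, t-BuOH, 85 °C; then NaOH, H2O/MeOH, reflux; HCl
Reagents that add atoms: sodium hydroxide, [Na+].[OH-]
Why: Stobbe condensation through the paraconic ester lactone gives the (E)-half-ester with the aryl group trans to the conjugated carboxyl, and saponification of the remaining ester gives the crystalline diacid.

Step 4
Reactants: 9 (E)-2-(4-methoxybenzylidene)succinic acid
Product: 11 (E)-2-(2-methoxy-2-oxoethyl)-3-(4-methoxyphenyl)prop-2-enoic acid, via cyclic anhydride 10 (not isolated)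
Conditions: Ac2O, 80 °C, evaporate; MeOH, 25 → 65 °C
Reagents that add atoms: methanol, CO
Why: Cyclic anhydride formation followed by regioselective alcoholysis at the non-conjugated, more electrophilic carbonyl (as with itaconic anhydride) leaves the conjugated carboxyl free, which is the regiochemistry the Stobbe half-ester itself does not give.

Step 5
Reactants: 11 (E)-2-(2-methoxy-2-oxoethyl)-3-(4-methoxyphenyl)prop-2-enoic acid; 5 3,5-bis(benzyloxy)-2-(trimethylsilyl)phenyl trifluoromethanesulfonate
Product: 14 rac-methyl 2-[(2S*,3R*)-5,7-bis(benzyloxy)-2-(4-methoxyphenyl)-4-oxochroman-3-yl]acetate, via aryne 12 (not isolated), via caesium acylphenoxide 13 (not isolated)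
Conditions: 5 (1.5 equiv), CsF (4 equiv), THF, 125 °C, sealed tube
Reagents that add atoms: none
Why: Fluoride-induced aryne insertion into the carboxyl C–O bond of an alpha,beta-unsaturated acid followed by 6-endo-trig oxa-Michael closure, the known route to chroman-4-ones; the flanking benzyloxy group sends the carboxylate to the remote aryne carbon, and C2/C3 form without control (trans expected as the main epimer), which is harmless because step 6 resolves C2 and epimerises C3.

Step 6
Reactants: 14 rac-methyl 2-[(2S*,3R*)-5,7-bis(benzyloxy)-2-(4-methoxyphenyl)-4-oxochroman-3-yl]acetate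
Product: 16 (3aS,4S,9bS)-7,9-bis(benzyloxy)-4-(4-methoxyphenyl)-3,3a,4,9b-tetrahydro-2H-furo[3,2-c]chromen-2-one, via all-cis hydroxy ester 15 (not isolated)
Conditions: RuCl[(S,S)-TsDPEN](p-cymene) (2 mol %), HCO2H/Et3N (1:3), EtOAc, 40 °C, to about half conversion; then DBU (cat.), rt
Reagents that add atoms: none
Why: Noyori–Ikariya asymmetric transfer hydrogenation used as a kinetic resolution at C2 with dynamic epimerisation at C3: the (S,S) catalyst delivers hydride to the ketone face that gives the (4S) alcohol, and only the (2S)-2,3-cis epimer offers that face free of both substituents, so the (2S) enantiomer is drained through its cis epimer while the (2R) antipode of 14 remains as ketone and is separated; the all-cis gamma-hydroxy ester then closes to the cis-fused lactone, which ties up the C4 hydroxyl and the acetate together.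

Step 7
Reactants: 16 (3aS,4S,9bS)-7,9-bis(benzyloxy)-4-(4-methoxyphenyl)-3,3a,4,9b-tetrahydro-2H-furo[3,2-c]chromen-2-one; 17 4-(benzyloxy)benzaldehyde
Product: 20 (3E,3aS,4S,9bS)-7,9-bis(benzyloxy)-3-[4-(benzyloxy)benzylidene]-4-(4-methoxyphenyl)-3,3a,4,9b-tetrahydro-2H-furo[3,2-c]chromen-2-one, via lithium aldolate 18 (not isolated), via aldol mesylate 19 (not isolated)
Conditions: LiN(SiMe3)2, THF, −78 °C; 17; MsCl, −78 → 0 °C; DBU, 0 °C → rt
Reagents that add atoms: none
Why: Lactone enolate aldol addition, mesylation of the aldolate and E1cB elimination (aldol condensation); the (E)-arylidene lactone with the aryl group away from the lactone carbonyl is the thermodynamic isomer, and the ring-fusion centres are not touched because the enolate has no leaving group in the beta position.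

Step 8
Reactants: 20 (3E,3aS,4S,9bS)-7,9-bis(benzyloxy)-3-[4-(benzyloxy)benzylidene]-4-(4-methoxyphenyl)-3,3a,4,9b-tetrahydro-2H-furo[3,2-c]chromen-2-one
Product: 23 (E)-3-[4-(benzyloxy)phenyl]-2-[(2S,3S,4S)-5,7-bis(benzyloxy)-2-(4-methoxyphenyl)-4-(triisopropylsilyloxy)chroman-3-yl]prop-2-enoic acid, via potassium hydroxy carboxylate 21 (not isolated), via bis-silyl derivative 22 (not isolated)
Conditions: KOH, THF/MeOH/H2O, rt, evaporate, toluene azeotrope; i-Pr3SiOTf (3 equiv), 2,6-lutidine, CH2Cl2, 0 °C → rt; then K2CO3, MeOH/THF/H2O, rt; pH 5 buffer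
Reagents that add atoms: potassium hydroxide, [K+].[OH-]; triisopropylsilyl trifluoromethanesulfonate, CC(C)[Si](OS(=O)(=O)C(F)(F)F)(C(C)C)C(C)C
Why: Saponification opens the lactone, the silyl triflate silylates both the carboxylate and the hindered C4 hydroxyl, and carbonate methanolysis cleaves only the silyl ester, the known way to turn a gamma-lactone into a gamma-silyloxy acid; the alkene keeps its (E) geometry and the mildly acidic work-up spares the acid-labile benzylic silyl ether.

Step 9
Reactants: 23 (E)-3-[4-(benzyloxy)phenyl]-2-[(2S,3S,4S)-5,7-bis(benzyloxy)-2-(4-methoxyphenyl)-4-(triisopropylsilyloxy)chroman-3-yl]prop-2-enoic acid; 5 3,5-bis(benzyloxy)-2-(trimethylsilyl)phenyl trifluoromethanesulfonate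
Product: 25 (2S,3S,4S)-5,7-bis(benzyloxy)-3-{(2R,3S)-5,7-bis(benzyloxy)-2-[4-(benzyloxy)phenyl]-4-oxochroman-3-yl}-2-(4-methoxyphenyl)-4-(triisopropylsilyloxy)chromane, via caesium acylphenoxide 24 (not isolated)
Conditions: 5 (1.5–2 equiv), CsF (4–5 equiv, dried), THF, 125 °C, sealed tube
Reagents that add atoms: none
Why: Fluoride removes the trimethylsilyl group of 5 and expels triflate, which releases aryne 12 in the flask once more exactly as in step 5, and the carboxylate of 23 attacks the aryne carbon remote from the flanking benzyloxy group so that the aryl anion forms next to that inductively stabilising oxygen. The aryl anion attacks the ester carbonyl in a 4-exo-trig closure and the four-membered alkoxide opens to the ortho-acyl phenoxide 24, which forms O1'–C8a' and C4'–C4a'. The phenoxide then adds to C2' of the enone in a 6-endo-trig oxa-Michael closure (O1'–C2') and the enolate is protonated at C3'. The closest known reaction type is the fluoride-induced insertion of arynes into the C–O bond of carboxylic acids, which gives ortho-hydroxyaryl ketones and, from alpha,beta-unsaturated acids, chroman-4-ones. C2' and C3' are under thermodynamic control because oxa-Michael addition and C3' enolisation are reversible at 125 °C in the presence of fluoride, so the 2',3'-trans arrangement with both substituents equatorial is expected. The sense relative to unit A rests on 1,2-induction from C3: in the staggered conformer with H3 and H3' anti, the desired isomer places the large silyloxy-bearing C4 beside the flat C4' carbonyl and C2 beside C2', whereas the other trans isomer forces C4 against the aryl-bearing C2', and the triisopropylsilyl group is chosen to make this bias as large as possible. Regioselectivity needs only the 3-alkoxy group of the aryne; chemoselectivity needs an inert unit A, which the C4 silyl ether secures by removing the C3 enolisation pathway, triisopropylsilyl being the common silyl group most resistant to fluoride. Dried CsF and a moderate excess of 5 should limit protonation of the aryl anion to the aryl ester and arylation of the phenoxide by a second aryne.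

Step 10
Reactants: 25 (2S,3S,4S)-5,7-bis(benzyloxy)-3-{(2R,3S)-5,7-bis(benzyloxy)-2-[4-(benzyloxy)phenyl]-4-oxochroman-3-yl}-2-(4-methoxyphenyl)-4-(triisopropylsilyloxy)chromane
Product: 26 (2R,3S)-5,7-bis(benzyloxy)-2-[4-(benzyloxy)phenyl]-3-[(2S,3R,4S)-5,7-bis(benzyloxy)-4-hydroxy-2-(4-methoxyphenyl)chroman-3-yl]chroman-4-one
Conditions: Bu4NF, AcOH (1:1), THF, 0 → 40 °C
Reagents that add atoms: none
Why: Fluoride cleavage of the silyl ether; acetic acid buffers the alkoxide so that unit B does not open by retro-oxa-Michael reaction, and no stereocentre is touched (the descriptor at C3 changes only because the priorities change).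

Step 11
Reactants: 26 (2R,3S)-5,7-bis(benzyloxy)-2-[4-(benzyloxy)phenyl]-3-[(2S,3R,4S)-5,7-bis(benzyloxy)-4-hydroxy-2-(4-methoxyphenyl)chroman-3-yl]chroman-4-one
Product: 27 (2S,3S)-5,7-bis(benzyloxy)-3-{(2R,3S)-5,7-bis(benzyloxy)-2-[4-(benzyloxy)phenyl]-4-oxochroman-3-yl}-2-(4-methoxyphenyl)chroman-4-one
Conditions: Dess–Martin periodinane, NaHCO3, CH2Cl2, 0 °C → rt
Reagents that add atoms: none
Why: Dess–Martin oxidation of the benzylic secondary alcohol under buffered, near-neutral conditions; no enolate is generated at C3, so the 2,3-cis arrangement should survive, and any cyclic hemiketal between the C4 hydroxyl and the C4' ketone is drained through its open form.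

Step 12
Reactants: 27 (2S,3S)-5,7-bis(benzyloxy)-3-{(2R,3S)-5,7-bis(benzyloxy)-2-[4-(benzyloxy)phenyl]-4-oxochroman-3-yl}-2-(4-methoxyphenyl)chroman-4-one
Product: 28 (2S,3S)-5,7-dihydroxy-3-[(2R,3S)-5,7-dihydroxy-2-(4-hydroxyphenyl)-4-oxochroman-3-yl]-2-(4-methoxyphenyl)chroman-4-one (CNP0196568.4)
Conditions: H2 (1 atm), Pd/C, EtOAc/MeOH, rt
Reagents that add atoms: none
Why: Hydrogenolysis of the five benzyl ethers over palladium under neutral conditions; the aryl ketones and the pyranone C–O bonds should be left intact at atmospheric pressure, the methyl ether stays, and no stereocentre is touched.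

## Compound list

1 | 3,5-bis(benzyloxy)phenol | Oc1cc(OCc2ccccc2)cc(OCc2ccccc2)c1 | starting material
2 | 3,5-bis(benzyloxy)-2-bromophenol | Oc1cc(OCc2ccccc2)cc(OCc2ccccc2)c1Br | intermediate
3 | [3,5-bis(benzyloxy)-2-bromophenoxy]trimethylsilane | C[Si](C)(C)Oc1cc(OCc2ccccc2)cc(OCc2ccccc2)c1Br | intermediate (not isolated)
4 | lithium 3,5-bis(benzyloxy)-2-(trimethylsilyl)phenoxide | [Li+].[O-]c1cc(OCc2ccccc2)cc(OCc2ccccc2)c1[Si](C)(C)C | intermediate (not isolated)
5 | 3,5-bis(benzyloxy)-2-(trimethylsilyl)phenyl trifluoromethanesulfonate | C[Si](C)(C)c1c(OCc2ccccc2)cc(OCc2ccccc2)cc1OS(=O)(=O)C(F)(F)F | intermediate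
6 | 4-methoxybenzaldehyde | COc1ccc(C=O)cc1 | starting material
7 | dimethyl succinate | COC(=O)CCC(=O)OC | starting material
8 | potassium (E)-3-(methoxycarbonyl)-4-(4-methoxyphenyl)but-3-enoate | COC(=O)/C(CC(=O)[O-])=C/c1ccc(OC)cc1.[K+] | intermediate (not isolated)
9 | (E)-2-(4-methoxybenzylidene)succinic acid | COc1ccc(/C=C(\CC(=O)O)C(=O)O)cc1 | intermediate
10 | (E)-3-(4-methoxybenzylidene)oxolane-2,5-dione | COc1ccc(/C=C2\CC(=O)OC2=O)cc1 | intermediate (not isolated)
11 | (E)-2-(2-methoxy-2-oxoethyl)-3-(4-methoxyphenyl)prop-2-enoic acid | COC(=O)C/C(C(=O)O)=C\c1ccc(OC)cc1 | intermediate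
12 | 3,5-bis(benzyloxy)benzyne (released from 5 in step 5; the same species arises again from 5 in the flask of step 9) | C1#CC=C(OCc2ccccc2)C=C1OCc1ccccc1 | intermediate (not isolated)
13 | caesium phenoxide of methyl (E)-3-[2,4-bis(benzyloxy)-6-hydroxybenzoyl]-4-(4-methoxyphenyl)but-3-enoate | COC(=O)C/C(C(=O)c1c([O-])cc(OCc2ccccc2)cc1OCc1ccccc1)=C\c1ccc(OC)cc1.[Cs+] | intermediate (not isolated)
14 | rac-methyl 2-[(2S*,3R*)-5,7-bis(benzyloxy)-2-(4-methoxyphenyl)-4-oxochroman-3-yl]acetate (2,3-trans, racemic, (2S,3R) enantiomer drawn) | COc1ccc([C@H]2Oc3cc(OCc4ccccc4)cc(OCc4ccccc4)c3C(=O)[C@@H]2CC(=O)OC)cc1 | intermediate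
15 | methyl 2-[(2S,3R,4S)-5,7-bis(benzyloxy)-4-hydroxy-2-(4-methoxyphenyl)chroman-3-yl]acetate (all-cis) | COc1ccc([C@H]2Oc3cc(OCc4ccccc4)cc(OCc4ccccc4)c3[C@@H](O)[C@H]2CC(=O)OC)cc1 | intermediate (not isolated)
16 | (3aS,4S,9bS)-7,9-bis(benzyloxy)-4-(4-methoxyphenyl)-3,3a,4,9b-tetrahydro-2H-furo[3,2-c]chromen-2-one (cis-fused, aryl cis to the lactone) | COc1ccc([C@H]2Oc3cc(OCc4ccccc4)cc(OCc4ccccc4)c3[C@H]5OC(=O)C[C@@H]25)cc1 | intermediate
17 | 4-(benzyloxy)benzaldehyde | O=Cc1ccc(OCc2ccccc2)cc1 | starting material
18 | lithium aldolate of 16 with 17 (mixture of diastereomers at the two new carbons) | COc1ccc([C@H]2Oc3cc(OCc4ccccc4)cc(OCc4ccccc4)c3[C@H]5OC(=O)C(C([O-])c6ccc(OCc7ccccc7)cc6)[C@@H]25)cc1.[Li+] | intermediate (not isolated)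
19 | methanesulfonate of the aldol adduct (mixture of diastereomers at the two new carbons) | COc1ccc([C@H]2Oc3cc(OCc4ccccc4)cc(OCc4ccccc4)c3[C@H]5OC(=O)C(C(OS(C)(=O)=O)c6ccc(OCc7ccccc7)cc6)[C@@H]25)cc1 | intermediate (not isolated)
20 | (3E,3aS,4S,9bS)-7,9-bis(benzyloxy)-3-[4-(benzyloxy)benzylidene]-4-(4-methoxyphenyl)-3,3a,4,9b-tetrahydro-2H-furo[3,2-c]chromen-2-one | COc1ccc([C@H]2Oc3cc(OCc4ccccc4)cc(OCc4ccccc4)c3[C@H]5OC(=O)/C(=C/c6ccc(OCc7ccccc7)cc6)[C@@H]25)cc1 | intermediate
21 | potassium (E)-3-[4-(benzyloxy)phenyl]-2-[(2S,3R,4S)-5,7-bis(benzyloxy)-4-hydroxy-2-(4-methoxyphenyl)chroman-3-yl]prop-2-enoate (all-cis chroman) | COc1ccc([C@H]2Oc3cc(OCc4ccccc4)cc(OCc4ccccc4)c3[C@@H](O)[C@H]2/C(C(=O)[O-])=C\c2ccc(OCc3ccccc3)cc2)cc1.[K+] | intermediate (not isolated)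
22 | triisopropylsilyl (E)-3-[4-(benzyloxy)phenyl]-2-[(2S,3S,4S)-5,7-bis(benzyloxy)-2-(4-methoxyphenyl)-4-(triisopropylsilyloxy)chroman-3-yl]prop-2-enoate | COc1ccc([C@H]2Oc3cc(OCc4ccccc4)cc(OCc4ccccc4)c3[C@@H](O[Si](C(C)C)(C(C)C)C(C)C)[C@H]2/C(C(=O)O[Si](C(C)C)(C(C)C)C(C)C)=C\c2ccc(OCc3ccccc3)cc2)cc1 | intermediate (not isolated)
23 | (E)-3-[4-(benzyloxy)phenyl]-2-[(2S,3S,4S)-5,7-bis(benzyloxy)-2-(4-methoxyphenyl)-4-(triisopropylsilyloxy)chroman-3-yl]prop-2-enoic acid (all-cis chroman) | COc1ccc([C@H]2Oc3cc(OCc4ccccc4)cc(OCc4ccccc4)c3[C@@H](O[Si](C(C)C)(C(C)C)C(C)C)[C@H]2/C(C(=O)O)=C\c2ccc(OCc3ccccc3)cc2)cc1 | intermediate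
24 | caesium phenoxide of (E)-1-[2,4-bis(benzyloxy)-6-hydroxyphenyl]-3-[4-(benzyloxy)phenyl]-2-[(2S,3S,4S)-5,7-bis(benzyloxy)-2-(4-methoxyphenyl)-4-(triisopropylsilyloxy)chroman-3-yl]prop-2-en-1-one | COc1ccc([C@H]2Oc3cc(OCc4ccccc4)cc(OCc4ccccc4)c3[C@@H](O[Si](C(C)C)(C(C)C)C(C)C)[C@H]2/C(C(=O)c2c([O-])cc(OCc3ccccc3)cc2OCc2ccccc2)=C\c2ccc(OCc3ccccc3)cc2)cc1.[Cs+] | intermediate (not isolated)
25 | (2S,3S,4S)-5,7-bis(benzyloxy)-3-{(2R,3S)-5,7-bis(benzyloxy)-2-[4-(benzyloxy)phenyl]-4-oxochroman-3-yl}-2-(4-methoxyphenyl)-4-(triisopropylsilyloxy)chromane | COc1ccc([C@H]2Oc3cc(OCc4ccccc4)cc(OCc4ccccc4)c3[C@@H](O[Si](C(C)C)(C(C)C)C(C)C)[C@H]2[C@@H]2C(=O)c3c(OCc4ccccc4)cc(OCc4ccccc4)cc3O[C@H]2c2ccc(OCc3ccccc3)cc2)cc1 | intermediate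
26 | (2R,3S)-5,7-bis(benzyloxy)-2-[4-(benzyloxy)phenyl]-3-[(2S,3R,4S)-5,7-bis(benzyloxy)-4-hydroxy-2-(4-methoxyphenyl)chroman-3-yl]chroman-4-one | COc1ccc([C@H]2Oc3cc(OCc4ccccc4)cc(OCc4ccccc4)c3[C@@H](O)[C@H]2[C@@H]2C(=O)c3c(OCc4ccccc4)cc(OCc4ccccc4)cc3O[C@H]2c2ccc(OCc3ccccc3)cc2)cc1 | intermediate
27 | (2S,3S)-5,7-bis(benzyloxy)-3-{(2R,3S)-5,7-bis(benzyloxy)-2-[4-(benzyloxy)phenyl]-4-oxochroman-3-yl}-2-(4-methoxyphenyl)chroman-4-one | COc1ccc([C@H]2Oc3cc(OCc4ccccc4)cc(OCc4ccccc4)c3C(=O)[C@H]2[C@@H]2C(=O)c3c(OCc4ccccc4)cc(OCc4ccccc4)cc3O[C@H]2c2ccc(OCc3ccccc3)cc2)cc1 | intermediate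
28 | (2S,3S)-5,7-dihydroxy-3-[(2R,3S)-5,7-dihydroxy-2-(4-hydroxyphenyl)-4-oxochroman-3-yl]-2-(4-methoxyphenyl)chroman-4-one (CNP0196568.4) | COc1ccc([C@H]2Oc3cc(O)cc(O)c3C(=O)[C@H]2[C@@H]2C(=O)c3c(O)cc(O)cc3O[C@H]2c2ccc(O)cc2)cc1 | target

## Step count and risks

Total: 12 steps. Longest linear sequence: 10 steps (from 6 and 7 through steps 3–12; equally from 1 through steps 1, 2 and 5–12).

**Step 9 (key step).** Three processes are most likely to go wrong. The aryl anion may be protonated before it reaches the hindered, alpha-branched carbonyl, which diverts material to the simple aryl ester. Fluoride may slowly cleave the C4 silyl ether at 125 °C. The induction from C3 may be weak, because the sense of the trans unit B is decided only by a conformational preference about C3–C3'; isomers of the wrong sense can be returned to equilibrium with base and recycled.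

Fallback, setting out from lactone 20 and bromophenol 2 and returning at 26: 2 is O-allylated (allyl bromide, K2CO3, DMF) to 1-(allyloxy)-3,5-bis(benzyloxy)-2-bromobenzene F1. Bromine–lithium exchange (n-BuLi, THF, −78 °C) and addition of the aryllithium to the lactone carbonyl of 20 should give, after ring opening, the allyl-protected hydroxy enone F2. Pd(PPh3)4 with morpholine then removes the allyl group to give the free ortho-hydroxyaryl enone F3, and F3 is closed by oxa-Michael addition with NaOAc in EtOH at 50 °C to 26. Steps 8 to 10 are bypassed, and the ring closure becomes a separate, mild operation that can be equilibrated or placed under catalyst control.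

**Step 6.** Epimerisation at C3 may be slower than reduction. The trans epimer would then be reduced in part and the resolution would lose both diastereo- and enantioselection.

Fallback, setting out from 14 and returning at 16: dehydrogenation with DDQ (dioxane, 100 °C) gives the flavone-3-acetate F4. Conjugate reduction with LiBH(s-Bu)3 at −78 °C, with protonation of the enolate at low temperature from the face opposite the C2 aryl group, gives the racemic 2,3-cis ketone F5 under kinetic control. The same ruthenium catalyst under the non-epimerising HCO2H/Et3N (5:2) mixture then acts as a plain kinetic resolution of F5 and gives 16 by way of 15.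

**Step 8.** The C4 hydroxyl may attack the transient silyl ester and re-form the lactone faster than it is silylated.

Fallback, setting out from 20 and returning at 23: after the KOH opening, the potassium carboxylate 21 is alkylated with allyl bromide in DMF to the hydroxy allyl ester F6. F6 is silylated with i-Pr3SiOTf and 2,6-lutidine to the silyl ether F7, and the allyl ester is cleaved under neutral conditions with Pd(PPh3)4 and morpholine at rt to give 23.

**Step 5.** The acidic allylic CH2 of 11 may protonate the aryl anion, so that the aryl ester forms in place of the ketone.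

Fallback, setting out from 1 and 6 and returning at 14: Houben–Hoesch acylation of 1 with methyl 3-cyanopropanoate (ZnCl2, HCl, Et2O, 0 °C) gives the ketiminium chloride F8, which aqueous hydrolysis turns into the ortho-hydroxyaryl ketone F9. Pyrrolidine-mediated aldol condensation of F9 with 6, followed by oxa-Michael closure (EtOH, 60 °C), gives 14.

## Further compounds

F1 | step 9 | 1-(allyloxy)-3,5-bis(benzyloxy)-2-bromobenzene | C=CCOc1cc(OCc2ccccc2)cc(OCc2ccccc2)c1Br
F2 | step 9 | (E)-1-[2-(allyloxy)-4,6-bis(benzyloxy)phenyl]-3-[4-(benzyloxy)phenyl]-2-[(2S,3R,4S)-5,7-bis(benzyloxy)-4-hydroxy-2-(4-methoxyphenyl)chroman-3-yl]prop-2-en-1-one | COc1ccc([C@H]2Oc3cc(OCc4ccccc4)cc(OCc4ccccc4)c3[C@@H](O)[C@H]2/C(C(=O)c2c(OCC=C)cc(OCc3ccccc3)cc2OCc2ccccc2)=C\c2ccc(OCc3ccccc3)cc2)cc1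
F3 | step 9 | (E)-1-[2,4-bis(benzyloxy)-6-hydroxyphenyl]-3-[4-(benzyloxy)phenyl]-2-[(2S,3R,4S)-5,7-bis(benzyloxy)-4-hydroxy-2-(4-methoxyphenyl)chroman-3-yl]prop-2-en-1-one | COc1ccc([C@H]2Oc3cc(OCc4ccccc4)cc(OCc4ccccc4)c3[C@@H](O)[C@H]2/C(C(=O)c2c(O)cc(OCc3ccccc3)cc2OCc2ccccc2)=C\c2ccc(OCc3ccccc3)cc2)cc1
F4 | step 6 | methyl 2-[5,7-bis(benzyloxy)-2-(4-methoxyphenyl)-4-oxo-4H-chromen-3-yl]acetate | COC(=O)Cc1c(-c2ccc(OC)cc2)oc2cc(OCc3ccccc3)cc(OCc3ccccc3)c2c1=O
F5 | step 6 | rac-methyl 2-[(2S*,3S*)-5,7-bis(benzyloxy)-2-(4-methoxyphenyl)-4-oxochroman-3-yl]acetate (2,3-cis, racemic, (2S,3S) enantiomer drawn) | COc1ccc([C@H]2Oc3cc(OCc4ccccc4)cc(OCc4ccccc4)c3C(=O)[C@H]2CC(=O)OC)cc1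
F6 | step 8 | allyl (E)-3-[4-(benzyloxy)phenyl]-2-[(2S,3R,4S)-5,7-bis(benzyloxy)-4-hydroxy-2-(4-methoxyphenyl)chroman-3-yl]prop-2-enoate | COc1ccc([C@H]2Oc3cc(OCc4ccccc4)cc(OCc4ccccc4)c3[C@@H](O)[C@H]2/C(C(=O)OCC=C)=C\c2ccc(OCc3ccccc3)cc2)cc1
F7 | step 8 | allyl (E)-3-[4-(benzyloxy)phenyl]-2-[(2S,3S,4S)-5,7-bis(benzyloxy)-2-(4-methoxyphenyl)-4-(triisopropylsilyloxy)chroman-3-yl]prop-2-enoate | COc1ccc([C@H]2Oc3cc(OCc4ccccc4)cc(OCc4ccccc4)c3[C@@H](O[Si](C(C)C)(C(C)C)C(C)C)[C@H]2/C(C(=O)OCC=C)=C\c2ccc(OCc3ccccc3)cc2)cc1
F8 | step 5 | 1-[2,4-bis(benzyloxy)-6-hydroxyphenyl]-4-methoxy-4-oxobutan-1-iminium chloride | COC(=O)CCC(=[NH2+])c1c(O)cc(OCc2ccccc2)cc1OCc1ccccc1.[Cl-]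
F9 | step 5 | methyl 4-[2,4-bis(benzyloxy)-6-hydroxyphenyl]-4-oxobutanoate | COC(=O)CCC(=O)c1c(O)cc(OCc2ccccc2)cc1OCc1ccccc1
A1 | alternative 1 | Diels–Alder adduct: 3-(4-pivaloyloxyphenyl)-6-[4-(benzyloxy)phenyl]-4-[2,4-bis(benzyloxy)-6-fluorobenzoyl]-5-(2-oxooxazolidine-3-carbonyl)cyclohexene | CC(C)(C)C(=O)Oc1ccc([C@H]2C=C[C@@H](c3ccc(OCc4ccccc4)cc3)[C@@H](C(=O)N3CCOC3=O)[C@@H]2C(=O)c2c(F)cc(OCc3ccccc3)cc2OCc2ccccc2)cc1
A2 | alternative 1 | (1E,3E)-1-(4-pivaloyloxyphenyl)-4-[4-(benzyloxy)phenyl]buta-1,3-diene | CC(C)(C)C(=O)Oc1ccc(/C=C/C=C/c2ccc(OCc3ccccc3)cc2)cc1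
A3 | alternative 1 | 3-{(E)-4-[2,4-bis(benzyloxy)-6-fluorophenyl]-4-oxobut-2-enoyl}oxazolidin-2-one | O=C(/C=C/C(=O)c1c(F)cc(OCc2ccccc2)cc1OCc1ccccc1)N1CCOC1=O
A4 | alternative 2 | protected target with a tert-butyldimethylsilyl ether at O5 of unit A | COc1ccc([C@H]2Oc3cc(OCc4ccccc4)cc(O[Si](C)(C)C(C)(C)C)c3C(=O)[C@H]2[C@@H]2C(=O)c3c(OCc4ccccc4)cc(OCc4ccccc4)cc3O[C@H]2c2ccc(OCc3ccccc3)cc2)cc1
A5 | alternative 2 | alpha-diazo ketone: (2R,3S)-5,7-bis(benzyloxy)-2-[4-(benzyloxy)phenyl]-3-{1-diazo-2-[4-(benzyloxy)-2-(tert-butyldimethylsilyloxy)-6-(4-methoxybenzyloxy)phenyl]-2-oxoethyl}chroman-4-one | COc1ccc(COc2cc(OCc3ccccc3)cc(O[Si](C)(C)C(C)(C)C)c2C(=O)C(=[N+]=[N-])[C@@H]2C(=O)c3c(OCc4ccccc4)cc(OCc4ccccc4)cc3O[C@H]2c2ccc(OCc3ccccc3)cc2)cc1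
A6 | alternative 3 | tetrabenzyl ether of the target with the 4-hydroxyphenyl group free | COc1ccc([C@H]2Oc3cc(OCc4ccccc4)cc(OCc4ccccc4)c3C(=O)[C@H]2[C@@H]2C(=O)c3c(OCc4ccccc4)cc(OCc4ccccc4)cc3O[C@H]2c2ccc(O)cc2)cc1
A7 | alternative 3 | (2S,3S)-5,7-bis(benzyloxy)-3-{1-[2,4-bis(benzyloxy)-6-hydroxyphenyl]-3-(4-hydroxyphenyl)-1-oxopropan-2-yl}-2-(4-methoxyphenyl)chroman-4-one | COc1ccc([C@H]2Oc3cc(OCc4ccccc4)cc(OCc4ccccc4)c3C(=O)[C@H]2[C@@H](Cc2ccc(O)cc2)C(=O)c2c(O)cc(OCc3ccccc3)cc2OCc2ccccc2)cc1
A8 | alternative 3 | para-quinone methide derived from A7 | COc1ccc([C@H]2Oc3cc(OCc4ccccc4)cc(OCc4ccccc4)c3C(=O)[C@H]2[C@@H](C=C2C=CC(=O)C=C2)C(=O)c2c(O)cc(OCc3ccccc3)cc2OCc2ccccc2)cc1
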